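The cyclobutene is disconnected at C3–C2' and C9–C1': a formal [2+2] of the C2'–Br/C1'–H edge of ring B across an exocyclic C3=C9 alkene on the chromane. The feature exploited is that the C3' oxygen of ring B and the C4 oxygen of the pyranone ring lie close enough to share one silicon atom. In a single palladium-catalysed operation the tethered aryl should add to C3, the β-hydrogen-free C9–Pd species should metalate C1'–H, and reductive elimination should close the spiro ring, the (4S)-carbinol dictating C3. The precursor is the diisopropylsilylene bis-ether linking (4S)-5,7-dimethoxy-3-methylidenechroman-4-ol to 2-bromo-6-methoxyphenol.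

Key step: step 5

Remark: locants are O1, C2, C3 (spiro), C4, C4a–C8a for the chromane, C9 for the cyclobutene CH2 and C1' (on C9), C2' (on C3), C3'–C6' for ring B; the spiro carbon of the target is (S), which requires the (4S)-carbinol, and because the 2,4,6-trioxygenated benzylic C4–O bond ionises easily, every operation from step 2 onward is kept neutral or basic.

Step 1
Reactants: 1 2-hydroxy-4,6-dimethoxybenzaldehyde; 2 2,3-dibromoprop-1-ene
Product: 3 2-[(2-bromoprop-2-en-1-yl)oxy]-4,6-dimethoxybenzaldehyde
Conditions: K2CO3, DMF, 50 °C
Reagents that add atoms: none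
Why: Williamson etherification, in which the phenoxide displaces the allylic bromide of 2 by SN2 while the vinylic bromide is inert.

Step 2
Reactants: 3 2-[(2-bromoprop-2-en-1-yl)oxy]-4,6-dimethoxybenzaldehyde
Product: 4 racemic 5,7-dimethoxy-3-methylidene-3,4-dihydro-2H-chromen-4-ol
Conditions: CrCl2 (4 equiv), NiCl2 (2 mol %), DMF, rt; aqueous work-up at pH 8; chromatography on Et3N-deactivated SiO2
Reagents that add atoms: none
Why: Intramolecular Nozaki–Hiyama–Kishi reaction, in which nickel-catalysed activation of the vinyl bromide and transfer to chromium give an alkenylchromium species that is covalent enough to keep its β-aryloxy group and adds 6-exo to the tethered aldehyde, closing ring C with the exocyclic alkene in place and C4 racemic.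

Step 3
Reactants: 4 racemic 5,7-dimethoxy-3-methylidene-3,4-dihydro-2H-chromen-4-ol
Product: 5 (4S)-5,7-dimethoxy-3-methylidene-3,4-dihydro-2H-chromen-4-ol
Conditions: immobilised Burkholderia cepacia lipase (Amano PS), vinyl acetate, t-BuOMe, 35 °C, run slightly past half conversion; separation on Et3N-deactivated SiO2
Reagents that add atoms: none
Why: Lipase-catalysed acylative kinetic resolution, in which the empirical lipase rule for secondary carbinols with the aryl ring as the large group (as in chroman-4-ol and 1-tetralol) predicts acetylation of the (4R)-alcohol, so the required (4S)-alcohol should be recovered unreacted, its configuration to be confirmed by chiral HPLC and MTPA ester analysis.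

Step 4
Reactants: 5 (4S)-5,7-dimethoxy-3-methylidene-3,4-dihydro-2H-chromen-4-ol; 6 2-bromo-6-methoxyphenol; 7 dichlorodi(propan-2-yl)silane
Product: 9 (4S)-4-{[(2-bromo-6-methoxyphenoxy)di(propan-2-yl)silyl]oxy}-5,7-dimethoxy-3-methylidene-3,4-dihydro-2H-chromene, via aryloxychlorosilane 8 (not isolated)
Conditions: 6, 7, Et3N, CH2Cl2, 0 °C to rt; then 5, DMAP (cat.), CH2Cl2, rt
Reagents that add atoms: none
Why: Stepwise nucleophilic substitution at silicon (mixed silyl bis-ether formation), in which the di-ortho-substituted phenol should stop at the monochloride 8 and this then silylates the C4 carbinol under amine base, so the ionisable alcohol never meets free acid or the dichlorosilane and C4 is untouched.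

Step 5
Reactants: 9 (4S)-4-{[(2-bromo-6-methoxyphenoxy)di(propan-2-yl)silyl]oxy}-5,7-dimethoxy-3-methylidene-3,4-dihydro-2H-chromene
Product: 10 (3S,4S)-siloxane-bridged spiro benzocyclobutene chromane, in which ring B is bonded to C3 through C2' and to C9H2 through C1', the C4–O–Si(i-Pr)2–O–C3' bridge is cis to the C3–C2' bond, and C4', C5 and C7 carry methoxy groups
Conditions: Pd[P(t-Bu)3]2 (10 mol %), Cs2CO3 (2 equiv), CsO2CCMe3 (30 mol %), 4 Å MS, mesitylene (0.02 M), 120 °C
Reagents that add atoms: none
Why: Proposed new method: zerovalent palladium should insert into the C2'–Br bond, the siloxane tether then forces syn migratory insertion of the C3=C9 alkene so that C2' bonds to C3, and the primary alkylpalladium at C9, whose β-carbon is quaternary and hydrogen-free, should palladate the only free ortho position C1'–H by carboxylate-assisted concerted metalation–deprotonation and then reductively eliminate C9–C1' from the five-membered palladacycle (Pd, C9, C3, C2', C1'). The closest known reaction types are the palladium-catalysed annulation of aryl bromides with norbornene to benzocyclobutenes, the benzocyclobutene synthesis by C(sp3)–H arylation of 2-bromo-tert-alkylbenzenes (same kind of aryl/CH2 palladacycle on a quaternary benzylic carbon, same bulky phosphine) and silicon-tethered intramolecular Heck cyclisations; their combination across a 1,1-disubstituted alkene is new. Two rings close: the temporary seven-membered ring (C3, C4, O, Si, O, C3', C2') by 7-exo-trig carbopalladation, and the cyclobutene (C3, C9, C1', C2') by C(sp2)–C(sp3) reductive elimination with contraction of the palladacycle. The new quaternary stereocentre C3 is controlled by the (4S)-carbinol, because the tether hangs from the C4 oxygen (pseudoaxial to avoid A(1,3) strain with the C5 methoxy group) and C2' can therefore reach only the alkene face syn to that oxygen, giving the cis (3S,4S) product. The step needs exo over 8-endo insertion, secured by the three-atom O–Si–O tether that spans to C3 but not comfortably to C9, and ring B regiocontrol, secured because bromine marks C2' next to the tethered C3' oxygen and C1' bears the only ortho hydrogen. The fluoride-free catalyst, the insoluble carbonate and the non-polar solvent are chosen so that the base-labile aryloxy–silicon bond survives, and high dilution disfavours intermolecular Heck coupling.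

Step 6
Reactants: 10 (3S,4S)-siloxane-bridged spiro benzocyclobutene chromane
Product: 11 (3S,4S)-3'-hydroxy-4',5,7-trimethoxy spiro[benzocyclobutene–chroman]-4-ol (free C4–OH and C3'–OH)
Conditions: Bu4NF (2.5 equiv), THF, 0 °C to rt; pH 7 phosphate buffer work-up
Reagents that add atoms: none
Why: Fluoride-mediated desilylation, in which both Si–O bonds of the silylene bridge are cleaved through the strong Si–F bond under basic conditions that leave the ionisable C4 carbinol, the cyclobutene and both stereocentres untouched.

Step 7
Reactants: 11 (3S,4S)-3'-hydroxy-4',5,7-trimethoxy spiro[benzocyclobutene–chroman]-4-ol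
Product: 12 (3S,4S)-3',4',5,7-tetramethoxy spiro[benzocyclobutene–chroman]-4-ol
Conditions: MeI, K2CO3, acetone, 40 °C
Reagents that add atoms: iodomethane, CI
Why: Williamson methylation, in which carbonate deprotonates only the phenol, so the C3' oxygen is methylated while the hindered secondary C4 alcohol stays free.

Step 8
Reactants: 12 (3S,4S)-3',4',5,7-tetramethoxy spiro[benzocyclobutene–chroman]-4-ol
Product: 13 (3S)-3',4',5,7-tetramethoxy spiro[benzocyclobutene–chroman]-4-one (target, CNP0192565.1)
Conditions: Pr4N[RuO4] (5 mol %), N-methylmorpholine N-oxide (1.5 equiv), 4 Å MS, CH2Cl2, rt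
Reagents that add atoms: none
Why: Ley–Griffith oxidation, a neutral catalytic perruthenate oxidation of the hindered benzylic C4 alcohol to the aryl ketone that avoids acid (no C4 cation, hence no ring expansion of the spiro cyclobutene) and cannot epimerise C3, which has no α-hydrogen.

Compound list
1 | 2-hydroxy-4,6-dimethoxybenzaldehyde | COc1cc(O)c(C=O)c(OC)c1 | starting material
2 | 2,3-dibromoprop-1-ene | BrCC(Br)=C | starting material
3 | 2-[(2-bromoprop-2-en-1-yl)oxy]-4,6-dimethoxybenzaldehyde | COc1cc(OCC(Br)=C)c(C=O)c(OC)c1 | intermediate
4 | racemic 5,7-dimethoxy-3-methylidene-3,4-dihydro-2H-chromen-4-ol | COc1cc(OC)c2c(c1)OCC(=C)C2O | intermediate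
5 | (4S)-5,7-dimethoxy-3-methylidene-3,4-dihydro-2H-chromen-4-ol | COc1cc(OC)c2c(c1)OCC(=C)[C@@H]2O | intermediate
6 | 2-bromo-6-methoxyphenol | COc1cccc(Br)c1O | starting material
7 | dichlorodi(propan-2-yl)silane | CC(C)[Si](Cl)(Cl)C(C)C | starting material
8 | (2-bromo-6-methoxyphenoxy)chlorodi(propan-2-yl)silane | COc1cccc(Br)c1O[Si](Cl)(C(C)C)C(C)C | intermediate
9 | (4S)-4-{[(2-bromo-6-methoxyphenoxy)di(propan-2-yl)silyl]oxy}-5,7-dimethoxy-3-methylidene-3,4-dihydro-2H-chromene | COc1cc(OC)c2c(c1)OCC(=C)[C@@H]2O[Si](C(C)C)(C(C)C)Oc1c(Br)cccc1OC | intermediate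
10 | (3S,4S)-siloxane-bridged spiro benzocyclobutene chromane (C4–O–Si(i-Pr)2–O–C3' bridge cis to C3–C2') | COc1cc(OC)c2c(c1)OC[C@@]1(Cc3ccc(OC)c4c31)[C@@H]2O[Si](C(C)C)(C(C)C)O4 | intermediate
11 | (3S,4S)-3'-hydroxy-4',5,7-trimethoxy spiro[benzocyclobutene–chroman]-4-ol | COc1cc(OC)c2c(c1)OC[C@@]1(Cc3ccc(OC)c(O)c31)[C@@H]2O | intermediate
12 | (3S,4S)-3',4',5,7-tetramethoxy spiro[benzocyclobutene–chroman]-4-ol | COc1cc(OC)c2c(c1)OC[C@@]1(Cc3ccc(OC)c(OC)c31)[C@@H]2O | intermediate
13 | (3S)-3',4',5,7-tetramethoxy spiro[benzocyclobutene–chroman]-4-one | COc1cc(OC)c2c(c1)OC[C@@]1(Cc3ccc(OC)c(OC)c31)C2=O | target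

Total step count: 8
Longest linear sequence: 8 steps (1 to 13); 6 and 7 enter at step 4.

Steps most likely to fail

Step 5 (proposed new method). The alkylpalladium intermediate may be diverted before the four-membered reductive elimination, by protonolysis of the palladacycle or by 8-endo insertion, or the aryloxy–silicon bond may be cleaved by the base before insertion. The fallback uses known chemistry only, sets out from 6 and rejoins the route at 13; it makes the cyclobutene first by an aryne [2+2] cycloaddition and builds ring C last. Methylation of 6 (MeI, K2CO3, acetone) should give 1-bromo-2,3-dimethoxybenzene F1. NaNH2 in THF with 1,1-dimethoxyethene should generate the aryne across C1'–C2' and trap it regioselectively, the nucleophilic CH2 adding to the aryne carbon remote from the methoxy group, to give 4,5-dimethoxybenzocyclobutenone dimethyl ketal F2. Hydrolysis (dilute HCl, THF) should give 4,5-dimethoxybicyclo[4.2.0]octa-1,3,5-trien-7-one F3, with the carbonyl carbon (the future C3) on C2'. Van Leusen reductive cyanation (TosMIC, t-BuOK, DME/EtOH) should give racemic 4,5-dimethoxybicyclo[4.2.0]octa-1,3,5-triene-7-carbonitrile F4. Deprotonation with LiN(i-Pr)2 and addition to formaldehyde installs C2 as racemic 7-(hydroxymethyl)-4,5-dimethoxybicyclo[4.2.0]octa-1,3,5-triene-7-carbonitrile F5. Mitsunobu etherification with 3,5-dimethoxyphenol (PPh3, diisopropyl azodicarboxylate, toluene) should give racemic 7-[(3,5-dimethoxyphenoxy)methyl]-4,5-dimethoxybicyclo[4.2.0]octa-1,3,5-triene-7-carbonitrile F6. Intramolecular Houben–Hoesch acylation (ZnCl2, HCl, Et2O; then hot water) closes ring C to the racemic spiro ketone F7. Preparative HPLC on a chiral stationary phase then separates 13 from the (R)-enantiomer of 13 F8.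

Step 3. Acylation may be slow or poorly enantioselective because the peri C5 methoxy group and the 3-methylidene group crowd the carbinol in the enzyme pocket. The fallback sets out from 3 and rejoins at 5; it creates the stereocentre in the ring closure instead of selecting it afterwards. A catalytic asymmetric Nozaki–Hiyama–Kishi cyclisation of 3 (CrCl2 10 mol %, chiral oxazoline–sulfonamide ligand, NiCl2 cat., Mn powder, Cp2ZrCl2, LiCl, MeCN) should give 5 directly, the ligand enantiomer being chosen for the (4S)-alcohol. It passes through no new isolable compound.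

Step 4. Redistribution at silicon to symmetrical bis-ethers, or incomplete silylation of the hindered carbinol by the bulky chlorosilane, may erode the precursor. The fallback sets out from 6 and rejoins at 9; it replaces the difunctional silane by a monofunctional hydrosilane whose Si–H is a latent leaving group. Phenol 6 with chlorodi(propan-2-yl)silane and Et3N should give (2-bromo-6-methoxyphenoxy)di(propan-2-yl)silane F9, which can be purified. N-Bromosuccinimide in CH2Cl2 at 0 °C converts it into bromo(2-bromo-6-methoxyphenoxy)di(propan-2-yl)silane F10, a more reactive electrophile than 8, and addition of 5 with Et3N and DMAP should then give 9.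

Further compounds
F1 | step 5 | 1-bromo-2,3-dimethoxybenzene | COc1cccc(Br)c1OC
F2 | step 5 | 4,5-dimethoxybenzocyclobutenone dimethyl ketal (2,3,8,8-tetramethoxybicyclo[4.2.0]octa-1,3,5-triene) | COc1ccc2CC(OC)(OC)c2c1OC
F3 | step 5 | 4,5-dimethoxybicyclo[4.2.0]octa-1,3,5-trien-7-one | COc1ccc2CC(=O)c2c1OC
F4 | step 5 | racemic 4,5-dimethoxybicyclo[4.2.0]octa-1,3,5-triene-7-carbonitrile | COc1ccc2CC(C#N)c2c1OC
F5 | step 5 | racemic 7-(hydroxymethyl)-4,5-dimethoxybicyclo[4.2.0]octa-1,3,5-triene-7-carbonitrile | COc1ccc2CC(CO)(C#N)c2c1OC
F6 | step 5 | racemic 7-[(3,5-dimethoxyphenoxy)methyl]-4,5-dimethoxybicyclo[4.2.0]octa-1,3,5-triene-7-carbonitrile | COc1cc(OC)cc(OCC2(C#N)Cc3ccc(OC)c(OC)c32)c1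
F7 | step 5 | racemic spiro ketone (racemate of 13) | COc1cc(OC)c2c(c1)OCC1(Cc3ccc(OC)c(OC)c31)C2=O
F8 | step 5 | (R)-enantiomer of 13 | COc1cc(OC)c2c(c1)OC[C@]1(Cc3ccc(OC)c(OC)c31)C2=O
F0 | step 3 | none | none
F9 | step 4 | (2-bromo-6-methoxyphenoxy)di(propan-2-yl)silane | COc1cccc(Br)c1O[SiH](C(C)C)C(C)C
F10 | step 4 | bromo(2-bromo-6-methoxyphenoxy)di(propan-2-yl)silane | COc1cccc(Br)c1O[Si](Br)(C(C)C)C(C)C
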